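**Conventions used throughout.** Ring A carries the formyl group (later the hydroxyl) at C1, the ether oxygen at C6 and bromine at C3 and C5. Ring B carries the ether oxygen at C1', the hydroxyl at C6' and bromine at C3' and C5'. Compound numbers: 1 catechol, 2 2-fluorobenzaldehyde, 3 2-(2-hydroxyphenoxy)benzaldehyde, 4–8 species passed through in the bromination flask, 9 the tetrabromo aldehyde, 10 its aryl formate, 11 the target.

Remark on the chemistry: hydroxy aldehyde 3 is treated as the open form; any cyclic hemiacetal tautomer is assumed to equilibrate with it.

## The problem

The target 11 is an achiral diaryl ether in which two ortho-dioxygenated benzene rings share one oxygen; no ring has to be closed and no stereocentre set, so the whole task is to place two hydroxyls, one ether link and four bromines on the right carbons. The two rings look alike but are not equivalent. In ring B the bromines at C3' and C5' lie para and ortho to the hydroxyl on C6', the pattern that any phenol bromination delivers. In ring A the bromines at C3 and C5 lie meta to the hydroxyl on C1 and para and ortho to the ether oxygen on C6, a pattern that bromination of a free phenol cannot give. A synthesis must therefore either bring ring A in already halogenated or hide the C1 hydroxyl behind a group that does not direct to C2 and C4 while the bromines enter. The groups at risk are the electron-rich phenols, which over-brominate and oxidise easily, and the four aryl C–Br bonds, which exclude hydrogenolysis, organolithium reagents and most late transition-metal couplings; the diaryl ether itself tolerates acid and peracid. The feature that makes the key step possible is that C1 of ring A is meta to both C3 and C5, which are at the same time para and ortho to the ether oxygen on C6. A formyl group at C1 therefore directs to the same two carbons as the ether oxygen, activates C6 for displacement of fluoride by a phenoxide, and can afterwards be exchanged for hydroxyl by oxidative aryl migration.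

## Retrosynthesis

**C1–O bond of ring A (11 back to 9 through 10).** The hydroxyl on C1 is traced back to a formyl group: target 11 comes from aryl formate 10 by solvolysis, and 10 from tetrabromo aldehyde 9 by Baeyer–Villiger oxidation. This cut is preferred to a methyl ether (still an ortho/para director), a nitro group (three operations to reach OH) or a boronate (lost by ipso-bromination), because the formyl group is the only placeholder that is both meta-directing and one oxidation away from the phenol. Precursor 9 is no simpler in atom count, but its bromine pattern can be written by electrophilic substitution. The forward step needs the electron-poor ring A to migrate in preference to hydride; the ortho aryloxy oxygen supports this.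

**Four C–Br bonds (9 back to 3).** All four halogens (C3', C5', C3, C5) are removed at once, leaving halogen-free 3. Cutting the ether first would need two separately brominated halves and a hindered C–O coupling. Cutting only the bromines of ring B would need a ring A building block that already carries both bromines; that option is held in reserve as the fallback. The forward reaction must do three things:
- brominate ring B para and ortho to its free hydroxyl;
- brominate ring A para and ortho to the ether oxygen, which is also meta to the formyl group;
- give ring A its second bromine before ring B accepts a third.

The third demand is the weak point, because dibrominated ring B still has ether-activated C–H bonds at C4' and C2', while ring A is deactivated by the formyl group. Two measures are therefore built into the step: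
- After ring B has taken its two bromines (4, then 5), its hydroxyl is converted in the flask into the trifluoroacetate 6. This withdrawing ester deactivates C2' and C4' and is lost again on aqueous work-up.
- Ring A is brominated (7, then 8) with an N-bromo imide in CF3CO2H containing a little H2SO4, not with Br2 and a Lewis acid. FeBr3 or AlCl3 would bind the formyl oxygen and the phenol and make ring A the least reactive ring.

**O–C6 bond (3 back to 1 and 2).** The ether is cut between the oxygen and ring A, giving catechol 1 and 2-fluorobenzaldehyde 2. The alternative cut at O–C1' would need an Ullmann-type coupling between an ortho-hydroxy aldehyde and a protected ortho-halophenol. Here the formyl group already activates the ortho fluoride for addition–elimination, so it serves three purposes in the route. Both fragments are commodity chemicals. The forward step must arylate only one hydroxyl of a symmetrical diol, which an excess of 1 should secure.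

## Roads not taken

Alternative 1: Ring A would be built de novo by cutting C5–C6 and C1–C2. 3,5-Dibromo-2H-pyran-2-one A1 and the aryloxyalkynyl boronate A2 would undergo [4+2] cycloaddition, and the bridged adduct would lose CO2 to give aryl boronate A3. Oxidation of the C–B bond and O-demethylation would follow.
- Merits: every bromine arrives in a building block, so no competition between rings arises, and the boronate of A3 is a direct hydroxyl precursor.
- Weak points: A2 is a sensitive ynol ether boronate, and the usual access through a lithiated alkynyl ether is hard to reconcile with two aryl bromides. The aryloxy half of A2 has both bromines meta to the oxygen that links it to the alkyne, so it cannot come from plain phenol bromination and needs a masking device of its own. The cycloaddition must place the aryloxy carbon next to the brominated pyrone carbon, which is not assured. A1 must be prepared.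
- Comparison: this road is better in positional certainty. The chosen plan offers three steps from two commodity chemicals against roughly three times as many, and needs no unproven regiochemistry in a thermal cycloaddition.

Alternative 2: The cut removes the C1'–O ether bond and the C6'–O hydroxyl bond of ring B together. Iodo sulfonate A4 and iPrMgCl would generate 3,5-dibromobenzyne A5. The magnesium salt of 2,4-dibromo-6-methoxyphenol A6 would add to aryne A5 at the carbon remote from bromine, and the resulting aryl magnesium species would be trapped with B(OMe)3 and oxidised with H2O2 to give A7. BBr3 demethylation would finish.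
- Merits: it is highly convergent. Both halves come from phenols brominated under hydroxyl control, and A6 already carries the pattern of ring A because its phenolic oxygen becomes the ether oxygen. The inductive effect of the adjacent bromine in A5 supports the regiochemistry of the addition.
- Weak points: the nucleophile is a hindered, weakly nucleophilic di-ortho-substituted phenoxide. The aryl magnesium intermediate has an ortho bromine and can eliminate to a second aryne before it is borylated. Iodine–magnesium exchange on A4 must be selective beside two C–Br bonds, and the later intermediates carry four.
- Comparison: in certainty of bromine placement this road is the better one. The chosen plan sets against it a shorter sequence (three steps against about six), no low-temperature three-component organometallic step, and a fallback through F2 that recovers the same positional certainty.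

Alternative 3: Ring B would be built de novo by cutting C1'–C2' and C5'–C6'. Pyrone A1 and the aryloxyketene dimethyl acetal A8 would undergo [4+2] cycloaddition, and loss of CO2 and methanol would give the dimethyl ether A9. Double demethylation with BBr3 would follow.
- Merits: bromine positions on ring B are fixed by the pyrone. The aryloxy part of A8 derives from the easily made A6. Both methyl ethers of A9 fall in one operation.
- Weak points: A8 is a hydrolytically fragile ketene acetal needing several steps. The ambiphilic pyrone A1 can react in more than one sense. Pyrone and acetal syntheses make the sequence long.
- Comparison: this road avoids the competition between ring A and ring B entirely. The chosen plan is far shorter and uses only classical aromatic chemistry, at the price of one demanding selectivity problem.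

Key step: step 2

## Route

Step 1
Reactants: 1 catechol (benzene-1,2-diol); 2 2-fluorobenzaldehyde
Product: 3 2-(2-hydroxyphenoxy)benzaldehyde
Conditions: 1 (3 equiv), K2CO3 (2 equiv), DMF, 100 °C, N2; excess 1 removed by aqueous washing
Reagents that add atoms: none
Why: Nucleophilic aromatic substitution by addition–elimination: the ortho formyl group stabilises the Meisenheimer intermediate and fluoride is the best leaving group for this mechanism; the excess of symmetrical catechol should suppress the second arylation, and exclusion of air protects the catecholate from oxidation.

Step 2
Reactants: 3 2-(2-hydroxyphenoxy)benzaldehyde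
Product: 9 3,5-dibromo-2-(3,5-dibromo-2-hydroxyphenoxy)benzaldehyde, via ring B monobromide 4 (not isolated), via ring B dibromide 5 (not isolated), via dibromide trifluoroacetate 6 (not isolated), via tribromide trifluoroacetate 7 (not isolated), via tetrabromide trifluoroacetate 8 (not isolated)
Conditions: NBS (2.05 equiv), CF3CO2H, 0 °C; (CF3CO)2O (3 equiv), rt; NBS (2.3 equiv), H2SO4 (ca. 15 vol%), 45 °C, dark; then Na2S2O3, NaHCO3, H2O/THF, rt
Reagents that add atoms: N-bromosuccinimide, BrN1C(=O)CCC1=O
Why: Four electrophilic aromatic substitutions run in one flask in a fixed order. In CF3CO2H at 0 °C the free hydroxyl on C6' is by far the strongest activator present, so the first two equivalents of NBS should enter para and then ortho to it (C3' then C5', giving 4 then 5), as in the dibromination of guaiacol-type phenols. Trifluoroacetic anhydride then converts that hydroxyl into the trifluoroacetate 6, a strongly electron-withdrawing ester meta to the two remaining C–H positions of ring B (C2' and C4'), which are also flanked by bromine, so ring B becomes the less reactive ring and the ipso and oxidative pathways of a free phenol are closed. NBS activated by CF3CO2H with a limited amount of H2SO4, the known system for brominating deactivated benzaldehydes meta to the formyl group without oxidising it, should then attack ring A at C3 (para to the ether oxygen) and at C5 (ortho to it), both of which are meta to the formyl group, giving 7 and then 8. The acid strength is held below that which fully protonates the formyl oxygen, and Lewis acids are avoided, because a bound formyl group would make ring A the more deactivated ring. No ring is closed and no stereocentre is formed. The selectivity required is that ring A takes its second bromine at C5 before ring B takes a third; it rests on the ester and the two bromines on ring B set against the agreeing ether and formyl directors on ring A. The aryl trifluoroacetate is an activated ester that aqueous NaHCO3 hydrolyses during work-up, so the isolated product is the free phenol 9; residual N-bromo imide is destroyed with Na2S2O3, which does not add to the formyl group.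

Step 3
Reactants: 9 3,5-dibromo-2-(3,5-dibromo-2-hydroxyphenoxy)benzaldehyde
Product: 11 3,5-dibromo-2-(3,5-dibromo-2-hydroxyphenoxy)phenol, via aryl formate 10 (not isolated)
Conditions: mCPBA (1.5 equiv), CH2Cl2, 0 °C to rt; then MeOH, HCl (cat.), rt
Reagents that add atoms: meta-chloroperoxybenzoic acid (mCPBA), OOC(=O)c1cccc(Cl)c1
Why: Baeyer–Villiger (Dakin-type) oxidation: the peracid adds to the formyl group and ring A, assisted by the lone pair of the ortho aryloxy oxygen, migrates to oxygen in the Criegee intermediate to give formate 10, which acid-catalysed methanolysis cleaves to the phenol; the electron-poor bromophenol of ring B, the aryl bromides and the diaryl ether are inert to mCPBA.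

## Compound list

1 | catechol (benzene-1,2-diol) | Oc1ccccc1O | starting material
2 | 2-fluorobenzaldehyde | O=Cc1ccccc1F | starting material
3 | 2-(2-hydroxyphenoxy)benzaldehyde | O=Cc1ccccc1Oc1ccccc1O | intermediate
4 | 2-(5-bromo-2-hydroxyphenoxy)benzaldehyde | O=Cc1ccccc1Oc1cc(Br)ccc1O | intermediate
5 | 2-(3,5-dibromo-2-hydroxyphenoxy)benzaldehyde | O=Cc1ccccc1Oc1cc(Br)cc(Br)c1O | intermediate
6 | 2,4-dibromo-6-(2-formylphenoxy)phenyl trifluoroacetate | O=Cc1ccccc1Oc1cc(Br)cc(Br)c1OC(=O)C(F)(F)F | intermediate
7 | 2,4-dibromo-6-(4-bromo-2-formylphenoxy)phenyl trifluoroacetate | O=Cc1cc(Br)ccc1Oc1cc(Br)cc(Br)c1OC(=O)C(F)(F)F | intermediate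
8 | 2,4-dibromo-6-(2,4-dibromo-6-formylphenoxy)phenyl trifluoroacetate | O=Cc1cc(Br)cc(Br)c1Oc1cc(Br)cc(Br)c1OC(=O)C(F)(F)F | intermediate
9 | 3,5-dibromo-2-(3,5-dibromo-2-hydroxyphenoxy)benzaldehyde | O=Cc1cc(Br)cc(Br)c1Oc1cc(Br)cc(Br)c1O | intermediate
10 | 3,5-dibromo-2-(3,5-dibromo-2-hydroxyphenoxy)phenyl formate | O=COc1cc(Br)cc(Br)c1Oc1cc(Br)cc(Br)c1O | intermediate
11 | 3,5-dibromo-2-(3,5-dibromo-2-hydroxyphenoxy)phenol | Oc1cc(Br)cc(Br)c1Oc1cc(Br)cc(Br)c1O | target

## Step count and risk

Total steps: 3. Longest linear sequence: 3 steps (1 and 2 to 3, to 9, to 11).

**Step 2 (key step), least certain.** The likeliest failure is bromination of ring B at C4' or C2' running ahead of the second substitution on ring A at C5. C5 is deactivated by the formyl group and the C3 bromine and is ortho to the bulky ether. The result would be over-bromination or misplacement of the fourth bromine onto ring B. Further possible failures are: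
- arrest at the tribromide stage;
- loss of the trifluoroacetyl group before ring A is complete;
- oxidation of the formyl C–H by the N-bromo imide;
- acid-promoted closure of the formyl carbon onto C2' of ring B to a xanthene-type skeleton.

The fallback gives up bromination of ring A in the presence of ring B. It sets out from catechol 1, which is arylated (K2CO3, DMF) with 3,5-dibromo-2-fluorobenzaldehyde F1 to give 3,5-dibromo-2-(2-hydroxyphenoxy)benzaldehyde F2. Br2 (2 equiv) in CH2Cl2 at 0 °C then brominates only ring B under hydroxyl control, ring A being already complete and strongly deactivated. The route is rejoined at 9.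

**Step 3.** In the Criegee intermediate hydride may migrate in place of the electron-poor, doubly brominated aryl group, which would oxidise the formyl group to the carboxylic acid level without making the C1–O bond. The hindered formyl group may also react sluggishly. The fallback removes the hydride from the competition. It sets out from 9: MeMgBr in excess (the first equivalent is consumed by the phenol) gives racemic 1-[3,5-dibromo-2-(3,5-dibromo-2-hydroxyphenoxy)phenyl]ethan-1-ol F3. Dess–Martin periodinane gives the methyl ketone 1-[3,5-dibromo-2-(3,5-dibromo-2-hydroxyphenoxy)phenyl]ethan-1-one F4. Baeyer–Villiger oxidation with mCPBA and CF3CO2H, in which aryl migrates in preference to methyl, gives 3,5-dibromo-2-(3,5-dibromo-2-hydroxyphenoxy)phenyl acetate F5. Methanolysis (K2CO3, MeOH, then acid) returns to the route at 11.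

**Step 1.** Arylation of both hydroxyls of catechol, air oxidation of the catecholate, or slow substitution by the hydrogen-bonded monoanion may erode the conversion to 3. The fallback uses a nucleophile with a single free hydroxyl. It sets out from 2, which is treated with 2-(benzyloxy)phenol F6 (K2CO3, DMF) to give 2-[2-(benzyloxy)phenoxy]benzaldehyde F7. BCl3 with pentamethylbenzene in CH2Cl2 at −78 °C removes the benzyl group without touching the aldehyde, and the route is rejoined at 3.

## Further compounds

F1 | step 2 | 3,5-dibromo-2-fluorobenzaldehyde | O=Cc1cc(Br)cc(Br)c1F
F2 | step 2 | 3,5-dibromo-2-(2-hydroxyphenoxy)benzaldehyde | O=Cc1cc(Br)cc(Br)c1Oc1ccccc1O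
F3 | step 3 | racemic 1-[3,5-dibromo-2-(3,5-dibromo-2-hydroxyphenoxy)phenyl]ethan-1-ol | CC(O)c1cc(Br)cc(Br)c1Oc1cc(Br)cc(Br)c1O
F4 | step 3 | 1-[3,5-dibromo-2-(3,5-dibromo-2-hydroxyphenoxy)phenyl]ethan-1-one | CC(=O)c1cc(Br)cc(Br)c1Oc1cc(Br)cc(Br)c1O
F5 | step 3 | 3,5-dibromo-2-(3,5-dibromo-2-hydroxyphenoxy)phenyl acetate | CC(=O)Oc1cc(Br)cc(Br)c1Oc1cc(Br)cc(Br)c1O
F6 | step 1 | 2-(benzyloxy)phenol | Oc1ccccc1OCc1ccccc1
F7 | step 1 | 2-[2-(benzyloxy)phenoxy]benzaldehyde | O=Cc1ccccc1Oc1ccccc1OCc1ccccc1
A1 | alternative 1 | 3,5-dibromo-2H-pyran-2-one | O=C1OC=C(Br)C=C1Br
A2 | alternative 1 | 2-[(3,5-dibromo-2-methoxyphenoxy)ethynyl]-4,4,5,5-tetramethyl-1,3,2-dioxaborolane | COc1c(Br)cc(Br)cc1OC#CB1OC(C)(C)C(C)(C)O1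
A3 | alternative 1 | 2-[3,5-dibromo-2-(3,5-dibromo-2-methoxyphenoxy)phenyl]-4,4,5,5-tetramethyl-1,3,2-dioxaborolane | CC1(C)OB(OC1(C)C)c1cc(Br)cc(Br)c1Oc1cc(Br)cc(Br)c1OC
A4 | alternative 2 | 2,4-dibromo-6-iodophenyl 4-chlorobenzenesulfonate | O=S(=O)(Oc1c(Br)cc(Br)cc1I)c1ccc(Cl)cc1
A5 | alternative 2 | 3,5-dibromobenzyne (3,5-dibromo-1,2-didehydrobenzene) | BrC1=CC(Br)=CC#C1
A6 | alternative 2 | 2,4-dibromo-6-methoxyphenol | COc1cc(Br)cc(Br)c1O
A7 | alternative 2 | 2,4-dibromo-6-(2,4-dibromo-6-methoxyphenoxy)phenol | COc1cc(Br)cc(Br)c1Oc1cc(Br)cc(Br)c1O
A8 | alternative 3 | 1,5-dibromo-2-[(2,2-dimethoxyethenyl)oxy]-3-methoxybenzene | COC(OC)=COc1c(Br)cc(Br)cc1OC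
A9 | alternative 3 | 1,5-dibromo-2-(3,5-dibromo-2-methoxyphenoxy)-3-methoxybenzene | COc1cc(Br)cc(Br)c1Oc1cc(Br)cc(Br)c1OC
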